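**Plan**
- Enabling feature: the benzene ring of the chroman is a 4-alkoxybenzoate. C8a carries O1, C4a carries C4 and C6 carries the carboxyl group. C8a and C4a can therefore be the carbonyl and α-carbon of a six-membered lactone O1–C2–C3–C4–C4a–C8a. C5–C8 and the carboxyl carbon correspond to the four diene carbons and the ester of methyl coumalate.
- Retrosynthetic cuts, in order: C4a–C5 together with C8a–C8, then O1–C8a (lactone), C3–C4, C2–C1' and C1'–C2'.
- Forward order: geranyl bromide is lengthened by one carbon and joined to a lactate template. An allyl group is then added, the pyranone ring is closed by oxidative lactonisation, and the benzene ring is built last on the silyl ketene acetal.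
- Stereochemistry: C2 comes from (S)-lactic acid by alkylation with self-regeneration of the stereocentre. C3 comes from a reagent-controlled allylboration ((−)-α-pinene series). The E olefin comes from geranyl bromide.

Key step: step 13

Remark: the SMILES is read as (2R,3R). Chroman numbering (O1, C2, C3, C4, C4a, C5–C8, C8a; chain C1'–C9') is used for all intermediates.

**Step 1**
Reactants: 1 (S)-lactic acid; 2 pivalaldehyde
Product: 3 (2S,5S)-2-tert-butyl-5-methyl-1,3-dioxolan-4-one (cis)
Conditions: 4-MeC6H4SO3H·H2O (cat.), H2SO4 (cat.), pentane, reflux, Dean–Stark; recrystallisation from pentane, −78 °C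
Reagents that add atoms: none
Why: Acid-catalysed acetalisation of an α-hydroxy acid with azeotropic water removal, in which the C5 methyl group biases the new acetal centre towards the cis isomer and low-temperature crystallisation should give the pure (2S,5S) compound.

**Step 2**
Reactants: 4 geranyl bromide; 5 thioanisole
Product: 6 (3E)-4,8-dimethylnona-3,7-dien-1-yl phenyl sulfide (homogeranyl phenyl sulfide)
Conditions: 5, n-BuLi, DABCO, THF, 0 °C; then 4, −78 °C → rt
Reagents that add atoms: none
Why: SN2 alkylation of a sulfur-stabilised organolithium by a primary allylic bromide adds the one missing chain carbon (C1') without touching the E olefin.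

**Step 3**
Reactants: 6 homogeranyl phenyl sulfide
Product: 8 (3E)-1-iodo-4,8-dimethylnona-3,7-diene (homogeranyl iodide), via sulfonium iodide 7 (not isolated)
Conditions: MeI (excess), NaI, DMF, 75 °C, dark
Reagents that add atoms: methyl iodide, CI; sodium iodide, [Na+].[I-]
Why: S-methylation gives a sulfonium salt from which iodide displaces thioanisole at the primary carbon (SN2 dealkylation of a sulfonium salt), while attack at methyl only regenerates MeI, so excess MeI should drive the exchange.

**Step 4**
Reactants: 3 (2S,5S)-2-tert-butyl-5-methyl-1,3-dioxolan-4-one; 8 homogeranyl iodide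
Product: 10 (2S,5R)-2-tert-butyl-5-[(3E)-4,8-dimethylnona-3,7-dien-1-yl]-5-methyl-1,3-dioxolan-4-one, via lithium enolate 9 (not isolated)
Conditions: 3 (excess), LiN(iPr)2, THF, −78 °C; then 8, DMPU, −78 → −20 °C
Reagents that add atoms: none
Why: Enolate alkylation with self-regeneration of the stereocentre, in which the planar enolate keeps only the acetal centre and its tert-butyl group shields one face, so the iodide enters trans to it in the place of the former hydrogen and sets C2 as (R).

**Step 5**
Reactants: 10 alkylated dioxolanone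
Product: 11 (2R,5E)-2,6,10-trimethylundeca-5,9-diene-1,2-diol
Conditions: LiAlH4, Et2O, 0 °C → rt; H2O/aq. NaOH work-up
Reagents that add atoms: none
Why: Hydride reduction of the acyl carbon and collapse of the resulting hemiacetal frees the 1,2-diol and removes the auxiliary as neopentyl alcohol, and the quaternary centre takes no part.

**Step 6**
Reactants: 11 diol
Product: 12 (2R,5E)-2,6,10-trimethyl-1,2-bis(trimethylsilyloxy)undeca-5,9-diene
Conditions: Me3SiCl, imidazole, DMF, 0 °C → rt
Reagents that add atoms: chlorotrimethylsilane, C[Si](C)(C)Cl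
Why: Standard silylation, since Me3SiCl with imidazole in DMF is active enough to cap the tertiary as well as the primary hydroxyl.

**Step 7**
Reactants: 12 bis-silyl ether
Product: 13 (2R,5E)-2,6,10-trimethyl-2-(trimethylsilyloxy)undeca-5,9-dienal
Conditions: (COCl)2, DMSO, CH2Cl2, −78 → −40 °C; Et3N, −78 → 0 °C
Reagents that add atoms: none
Why: Swern oxidation applied directly to the silyl ether, in which the unhindered primary Me3Si ether is exchanged by the chlorosulfonium salt and oxidised while the tertiary one stays, so the free α-hydroxy aldehyde is avoided and the product, lacking an α-hydrogen, cannot epimerise.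

**Step 8**
Reactants: 13 α-silyloxy aldehyde; 14 allylmagnesium bromide
Product: 17 (4R,5R,8E)-5,9,13-trimethyltetradeca-1,8,12-triene-4,5-diol, via borinate 15 (not isolated), via silyl ether alcohol 16 (not isolated)
Conditions: (+)-Ipc2BOMe [(−)-α-pinene series], 14, Et2O, −78 °C → rt; 13, −78 °C; NaOH, H2O2, 0 °C → rt; crude, 1 M HCl, THF, 0 °C
Reagents that add atoms: none
Why: Brown allylboration through a closed chair transition state, where the α-carbon of 13 carries two similar alkyl groups so substrate bias is small and the isopinocampheyl groups of the (−)-α-pinene series deliver allyl to the face that gives (R) at C3 (their known sense with tert-alkyl aldehydes), after which dilute acid cleaves the tertiary Me3Si ether.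

**Step 9**
Reactants: 17 diol
Product: 18 (4R,5R,8E)-4-(tert-butyldimethylsilyloxy)-5,9,13-trimethyltetradeca-1,8,12-trien-5-ol
Conditions: tBuMe2SiOTf (1 equiv), 2,6-lutidine, CH2Cl2, −78 °C
Reagents that add atoms: tert-butyldimethylsilyl triflate, CC(C)(C)[Si](C)(C)OS(=O)(=O)C(F)(F)F
Why: Selective silylation, since at low temperature one equivalent of the silyl triflate should react at the secondary hydroxyl much faster than at the neighbouring tertiary one, which must stay free for the lactone.

**Step 10**
Reactants: 18 silyl ether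
Product: 20 (4R,5R,8E)-4-(tert-butyldimethylsilyloxy)-5,9,13-trimethyltetradeca-8,12-diene-1,5-diol, via B-alkyl-9-BBN adduct 19 (not isolated)
Conditions: 9-BBN, THF, 0 °C → rt; NaOH, H2O2, 0 °C
Reagents that add atoms: hydrogen peroxide, OO
Why: Hydroboration–oxidation, in which 9-BBN discriminates strongly between the monosubstituted terminal alkene and the two trisubstituted chain alkenes and places boron on the terminal carbon, the future C8a.

**Step 11**
Reactants: 20 1,5-diol
Product: 22 (5R,6R)-5-(tert-butyldimethylsilyloxy)-6-[(3E)-4,8-dimethylnona-3,7-dien-1-yl]-6-methyloxan-2-one, via lactol 21 (not isolated)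
Conditions: TEMPO (2,2,6,6-tetramethylpiperidin-1-oxyl, cat.), PhI(OAc)2, CH2Cl2, rt
Reagents that add atoms: none
Why: Oxoammonium-mediated oxidative lactonisation of a 1,5-diol, in which the primary alcohol is oxidised to the aldehyde, the tertiary hydroxyl closes the lactol and a second oxidation gives the δ-lactone, while the protected C3 oxygen cannot divert the material to a γ-lactone.

**Step 12**
Reactants: 22 δ-lactone
Product: 24 (2R,3R)-3,6-bis(tert-butyldimethylsilyloxy)-2-[(3E)-4,8-dimethylnona-3,7-dien-1-yl]-2-methyl-3,4-dihydro-2H-pyran, via lithium enolate 23 (not isolated)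
Conditions: LiN(iPr)2, THF, −78 °C; tBuMe2SiCl, DMPU, −78 → 0 °C; pentane, ice-cold pH 7 buffer wash; used crude
Reagents that add atoms: tert-butyldimethylsilyl chloride, CC(C)(C)[Si](C)(C)Cl
Why: Kinetic enolisation and O-silylation in the presence of a dipolar cosolvent (the conditions used to make ketene acetals for the Ireland–Claisen rearrangement), and the C3 oxygen is γ to the carbonyl so β-elimination is not possible.

**Step 13**
Reactants: 24 silyl ketene acetal; 25 methyl coumalate
Product: 28 methyl (2R,3R)-3-(tert-butyldimethylsilyloxy)-2-[(3E)-4,8-dimethylnona-3,7-dien-1-yl]-2-methylchroman-6-carboxylate, via bridged lactone 26 (not isolated), via dihydroarene 27 (not isolated)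
Conditions: 25 (excess, freshly sublimed), PhMe, 110 °C, sealed tube, argon, base-washed glass; then 1,8-diazabicyclo[5.4.0]undec-7-ene (DBU, cat.), rt
Reagents that add atoms: none
Why: The electron-rich C4a=C8a double bond of 24 and the electron-poor diene C3–C6 of 25 combine in an inverse-electron-demand Diels–Alder reaction in which nucleophilic C4a bonds to pyrone C6 (β to the ester) and C8a bonds to pyrone C3 to give 26, cycloreversion expels CO2 to give 27, and loss of tBuMe2SiOH across C8a–C4a leaves the arene. The closest known reaction type is the conversion of ketene acetals and enol ethers with methyl coumalate into 4-alkoxybenzoates. The only ring closed is the benzene ring, by an intermolecular [4+2] cycloaddition that forms C4a–C5 and C8a–C8 suprafacially on both partners, the pyran ring being already in place. No lasting stereocentre is made, because the transient centres at C4a, C8a, C5 and C8 are erased on aromatisation, so endo/exo and facial selectivity are irrelevant and C2 and C3 lie outside the reacting π system. Regioselectivity (ester at C6, para to O1) follows from pairing the largest donor coefficient at C4a with the largest acceptor coefficient at pyrone C6, and chemoselectivity over the two trisubstituted chain olefins follows from the much higher donor ability of the ketene acetal. The choice between expelling the silanolate and expelling O1 is biased three ways: the silanolate is much the weaker base and better nucleofuge, the bulky silyl group resists attack or transfer at silicon (which would unmask a hemiketal that collapses to the ring-opened phenol), and in the DBU-generated dienolate of 27 the exocyclic C8a–OSi bond stands across the ring plane while the fused pyran holds C8a–O1 close to that plane.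

**Step 14**
Reactants: 28 silyl-protected chroman ester
Product: 29 methyl (2R,3R)-2-[(3E)-4,8-dimethylnona-3,7-dien-1-yl]-3-hydroxy-2-methylchroman-6-carboxylate
Conditions: Bu4NF, THF, rt → 45 °C
Reagents that add atoms: none
Why: Fluoride-induced cleavage of the silyl ether, driven by the strong Si–F bond, under which the methyl ester, aryl ether and olefins are inert.

**Step 15**
Reactants: 29 hydroxy ester
Product: 31 target, via lithium carboxylate 30 (not isolated)
Conditions: LiOH, THF/MeOH/H2O, 45 °C; then 1 M HCl to pH 3, 0 °C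
Reagents that add atoms: lithium hydroxide, [Li+].[OH-]
Why: Saponification of the benzoate by acyl–oxygen cleavage followed by brief cold acidification, under which neither stereocentre is acidic or prone to ionise.

**Compound list**
1 | (S)-lactic acid | C[C@H](O)C(=O)O | starting material
2 | pivalaldehyde | CC(C)(C)C=O | starting material
3 | (2S,5S)-2-tert-butyl-5-methyl-1,3-dioxolan-4-one | C[C@@H]1O[C@H](C(C)(C)C)OC1=O | intermediate
4 | geranyl bromide | CC(C)=CCC/C(C)=C/CBr | starting material
5 | thioanisole | CSc1ccccc1 | starting material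
6 | homogeranyl phenyl sulfide | CC(C)=CCC/C(C)=C/CCSc1ccccc1 | intermediate
7 | homogeranyl(methyl)phenylsulfonium iodide (sulfur centre undefined) | CC(C)=CCC/C(C)=C/CC[S+](C)c1ccccc1.[I-] | intermediate
8 | homogeranyl iodide | CC(C)=CCC/C(C)=C/CCI | intermediate
9 | lithium enolate of 3 | CC1=C([O-])O[C@@H](C(C)(C)C)O1.[Li+] | intermediate
10 | (2S,5R)-2-tert-butyl-5-[(3E)-4,8-dimethylnona-3,7-dien-1-yl]-5-methyl-1,3-dioxolan-4-one | CC(C)=CCC/C(C)=C/CC[C@@]1(C)O[C@H](C(C)(C)C)OC1=O | intermediate
11 | (2R,5E)-2,6,10-trimethylundeca-5,9-diene-1,2-diol | CC(C)=CCC/C(C)=C/CC[C@@](C)(O)CO | intermediate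
12 | (2R,5E)-2,6,10-trimethyl-1,2-bis(trimethylsilyloxy)undeca-5,9-diene | CC(C)=CCC/C(C)=C/CC[C@@](C)(O[Si](C)(C)C)CO[Si](C)(C)C | intermediate
13 | (2R,5E)-2,6,10-trimethyl-2-(trimethylsilyloxy)undeca-5,9-dienal | CC(C)=CCC/C(C)=C/CC[C@@](C)(O[Si](C)(C)C)C=O | intermediate
14 | allylmagnesium bromide | C=CC[Mg]Br | starting material
15 | diisopinocampheylborinate of 16 | CC(C)=CCC/C(C)=C/CC[C@@](C)(O[Si](C)(C)C)[C@H](OB([C@H]1C[C@H]2C[C@@H]([C@@H]1C)C2(C)C)[C@H]3C[C@H]4C[C@@H]([C@@H]3C)C4(C)C)CC=C | intermediate
16 | (4R,5R,8E)-5,9,13-trimethyl-5-(trimethylsilyloxy)tetradeca-1,8,12-trien-4-ol | CC(C)=CCC/C(C)=C/CC[C@@](C)(O[Si](C)(C)C)[C@H](O)CC=C | intermediate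
17 | (4R,5R,8E)-5,9,13-trimethyltetradeca-1,8,12-triene-4,5-diol | CC(C)=CCC/C(C)=C/CC[C@@](C)(O)[C@H](O)CC=C | intermediate
18 | (4R,5R,8E)-4-(tert-butyldimethylsilyloxy)-5,9,13-trimethyltetradeca-1,8,12-trien-5-ol | CC(C)=CCC/C(C)=C/CC[C@@](C)(O)[C@H](O[Si](C)(C)C(C)(C)C)CC=C | intermediate
19 | B-alkyl-9-borabicyclo[3.3.1]nonane from 18 | CC(C)=CCC/C(C)=C/CC[C@@](C)(O)[C@H](O[Si](C)(C)C(C)(C)C)CCCB1C2CCCC1CCC2 | intermediate
20 | (4R,5R,8E)-4-(tert-butyldimethylsilyloxy)-5,9,13-trimethyltetradeca-8,12-diene-1,5-diol | CC(C)=CCC/C(C)=C/CC[C@@](C)(O)[C@H](O[Si](C)(C)C(C)(C)C)CCCO | intermediate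
21 | lactol of 22 (anomeric centre undefined) | CC(C)=CCC/C(C)=C/CC[C@@]1(C)OC(O)CC[C@H]1O[Si](C)(C)C(C)(C)C | intermediate
22 | (5R,6R)-5-(tert-butyldimethylsilyloxy)-6-[(3E)-4,8-dimethylnona-3,7-dien-1-yl]-6-methyloxan-2-one | CC(C)=CCC/C(C)=C/CC[C@@]1(C)OC(=O)CC[C@H]1O[Si](C)(C)C(C)(C)C | intermediate
23 | lithium enolate of 22 | CC(C)=CCC/C(C)=C/CC[C@@]1(C)OC([O-])=CC[C@H]1O[Si](C)(C)C(C)(C)C.[Li+] | intermediate
24 | (2R,3R)-3,6-bis(tert-butyldimethylsilyloxy)-2-[(3E)-4,8-dimethylnona-3,7-dien-1-yl]-2-methyl-3,4-dihydro-2H-pyran | CC(C)=CCC/C(C)=C/CC[C@@]1(C)OC(O[Si](C)(C)C(C)(C)C)=CC[C@H]1O[Si](C)(C)C(C)(C)C | intermediate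
25 | methyl coumalate (methyl 2-oxo-2H-pyran-5-carboxylate) | COC(=O)C1=COC(=O)C=C1 | starting material
26 | bridged lactone cycloadduct (four transient centres undefined) | CC(C)=CCC/C(C)=C/CC[C@@]1(C)OC2(O[Si](C)(C)C(C)(C)C)C3C=C(C(=O)OC)C(OC3=O)C2C[C@H]1O[Si](C)(C)C(C)(C)C | intermediate
27 | 4a,8a-dihydrochroman after CO2 loss (C4a and C8a undefined) | CC(C)=CCC/C(C)=C/CC[C@@]1(C)OC2(O[Si](C)(C)C(C)(C)C)C=CC(C(=O)OC)=CC2C[C@H]1O[Si](C)(C)C(C)(C)C | intermediate
28 | methyl (2R,3R)-3-(tert-butyldimethylsilyloxy)-2-[(3E)-4,8-dimethylnona-3,7-dien-1-yl]-2-methylchroman-6-carboxylate | CC(C)=CCC/C(C)=C/CC[C@@]1(C)Oc2ccc(C(=O)OC)cc2C[C@H]1O[Si](C)(C)C(C)(C)C | intermediate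
29 | methyl (2R,3R)-2-[(3E)-4,8-dimethylnona-3,7-dien-1-yl]-3-hydroxy-2-methylchroman-6-carboxylate | CC(C)=CCC/C(C)=C/CC[C@@]1(C)Oc2ccc(C(=O)OC)cc2C[C@H]1O | intermediate
30 | lithium carboxylate of 31 | CC(C)=CCC/C(C)=C/CC[C@@]1(C)Oc2ccc(C(=O)[O-])cc2C[C@H]1O.[Li+] | intermediate
31 | target, (2R,3R) | CC(C)=CCC/C(C)=C/CC[C@@]1(C)Oc2ccc(C(=O)O)cc2C[C@H]1O | target

**Count**
Total: 15 steps. Longest linear sequence: 14 steps (4 → 31, steps 2–15).

**Steps most likely to fail**

Step 13. Aromatisation may expel the ring oxygen instead of the silanolate. Alternatively, silyl transfer within a zwitterionic Michael-type adduct may stop the sequence before the second bond forms.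
- The fallback keeps the same bond set but replaces silicon by sulfur. It sets out from 22 and comes back at 28.
- Lawesson's reagent (PhMe, 90 °C) converts 22 into the thionolactone F1.
- LiN(iPr)2 followed by MeI alkylates the thioenolate on sulfur to give the ketene O,S-acetal F2.
- Heating F2 with 25 in PhMe gives, after loss of CO2, the dihydroarene F3.
- In F3 methanethiolate is by far the better leaving group than O1, and there is no silicon to be attacked or transferred. Loss of MeSH gives 28.

Step 4. SN2 attack on the unactivated homoallylic iodide may be slower than decay of the enolate or E2 loss of HI.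
- The fallback buys the quaternary centre instead of making it. It sets out from 4 and comes back at 11.
- PhSO2Na (DMF, rt) turns 4 into geranyl phenyl sulfone F4.
- Its lithio derivative (n-BuLi, THF/DMPU, −78 °C) opens the lithium alkoxide of commercial (S)-2-methylglycidol (C[C@]1(CO)CO1) at the unsubstituted epoxide carbon. This gives the hydroxy sulfone F5 as epimers at the sulfone carbon.
- PdCl2(dppp)-catalysed hydride displacement with LiBHEt3 then removes the sulfonyl group without moving the E olefin and gives 11.

Step 8. Addition to the neopentyl-type carbonyl may be sluggish or show poor facial selectivity.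
- The fallback sets C3 by reduction instead of by C–C bond formation. It sets out from 13 and comes back at 16.
- Reagent 14 (Et2O, −78 °C) adds without selectivity to give the epimeric alcohols F6.
- Dess–Martin periodinane buffered with NaHCO3 gives the ketone F7.
- Corey–Bakshi–Shibata reduction follows, using (S)-1-methyl-3,3-diphenyltetrahydro-1H,3H-pyrrolo[1,2-c][1,3,2]oxazaborole and catecholborane (PhMe, −78 °C).
- This reduction differentiates the quaternary C2 (large) from the allyl CH2 (small) and should give 16. Compound 16 rejoins the route at the acid treatment of step 8.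

**Further compounds**
F1 | step 13 | (5R,6R)-5-(tert-butyldimethylsilyloxy)-6-[(3E)-4,8-dimethylnona-3,7-dien-1-yl]-6-methyloxane-2-thione | CC(C)=CCC/C(C)=C/CC[C@@]1(C)OC(=S)CC[C@H]1O[Si](C)(C)C(C)(C)C
F2 | step 13 | (2R,3R)-3-(tert-butyldimethylsilyloxy)-2-[(3E)-4,8-dimethylnona-3,7-dien-1-yl]-2-methyl-6-(methylsulfanyl)-3,4-dihydro-2H-pyran | CC(C)=CCC/C(C)=C/CC[C@@]1(C)OC(SC)=CC[C@H]1O[Si](C)(C)C(C)(C)C
F3 | step 13 | 8a-(methylsulfanyl)-4a,8a-dihydrochroman analogue of 27 (C4a and C8a undefined) | CC(C)=CCC/C(C)=C/CC[C@@]1(C)OC2(SC)C=CC(C(=O)OC)=CC2C[C@H]1O[Si](C)(C)C(C)(C)C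
F4 | step 4 | geranyl phenyl sulfone | CC(C)=CCC/C(C)=C/CS(=O)(=O)c1ccccc1
F5 | step 4 | (2R,5E)-2,6,10-trimethyl-4-(phenylsulfonyl)undeca-5,9-diene-1,2-diol (C4 undefined) | CC(C)=CCC/C(C)=C/C(C[C@@](C)(O)CO)S(=O)(=O)c1ccccc1
F6 | step 8 | (5R,8E)-5,9,13-trimethyl-5-(trimethylsilyloxy)tetradeca-1,8,12-trien-4-ol (C4 epimers) | CC(C)=CCC/C(C)=C/CC[C@@](C)(O[Si](C)(C)C)C(O)CC=C
F7 | step 8 | (5R,8E)-5,9,13-trimethyl-5-(trimethylsilyloxy)tetradeca-1,8,12-trien-4-one | CC(C)=CCC/C(C)=C/CC[C@@](C)(O[Si](C)(C)C)C(=O)CC=C
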